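Which of the four flasks ends with the most E, and how much does each hold?

| flask | J | Z | temperature | time |
|---|---|---|---|---|
| south-east | 0.80 M | 0.0800 M | −10 °C | 8.0 min |
| north-west | 0.80 M | 0.0800 M | 15 °C | 8.0 min |
| west | 0.80 M | 0.0800 M | 65 °C | 8.0 min |
| east | 0.80 M | 0.0800 M | 40 °C | 8.0 min |

    X + Z → X.Z (k1 = 0.37 L mol⁻¹ s⁻¹, Ea1 = 47.0 kJ mol⁻¹)
    J ⇌ X, rate k2*(cs2 - [X]) while solid is left; crystals form when [X] > cs2 (cs2 = 0.50 M, k2 = 0.35 s⁻¹)
    X + Q → X.Q (k3 = 0.0017 L mol⁻¹ s⁻¹, Ea3 = 58.0 kJ mol⁻¹)
    X ⇌ E + Q (K4 = 0.41 M, k4 = 0.021 s⁻¹, Ea4 = 83.0 kJ mol⁻¹, ΔH4 = 24.0 kJ mol⁻¹)
    (constants at 40 °C)

- as a solid, counted per litre of solution: J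
- the constants hold at 40 °C; other temperatures follow from the activation energies and enthalpies
- at the start none of J is in solution
- what has only dissolved of J counts as not reacted

* the flask with the highest amount of E, in percent of the J charged ("all alike" if they lie within 1.5 percentage points) (south-east / north-west / west / east / all alike)
* final E, as a percentage of the J charged, in south-east
* final E, as a percentage of the J charged, in north-west
* final E, as a percentage of the J charged, in west
* final E, as a percentage of the J charged, in east

I begin with the balance of the smaller charge. Z is the limiting reagent, since J is charged at ten times its amount, and each Z binds one X. At 40 °C with X near 0.50 M, Z lasts about 5.41 s, far shorter than 8.0 min, so in the warm flasks I take it as bound. That leaves a pool of 0.720 M for step 4.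

Step 4 has a time of 47.6 s at 40 °C, again well inside the run, so I let it reach equilibrium. With step 3 set aside, Q equals E, so I solve E·E/(pool − E) = K. For west, with K at 0.810 M, the answer as a share of the J charged is 57.4%, and I call this the ceiling of E. For east it is 47.0%, and the X left there, 0.344 M, lies below the solubility. In south-east, with K at 0.0711 M, my balance keeps solid J with X at the solubility, so there E·E equals K times the solubility and the ceiling is 23.6%, lower than east's. North-west lies between them in temperature, so its K does too. For the two cold flasks I commit to no number beyond these marks, and I put west first, its ceiling being higher than those of east and south-east.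

The weak link is step 3, which I have ignored. With X.Q formed, Q is E minus X.Q, and X is the pool minus E minus X.Q. At the rate that the X and Q of the ceiling give in east, step 3 makes about 0.106 M of X.Q within the run, and putting that into the balance gives 46.5%, which is 0.50 percentage points below the ceiling of east. West is hotter, and step 3 gains a factor of 360 from the coldest flask to the hottest. With X and Q both at zero, the balance puts E and X.Q each at 45.0% of the J charged. My guess for west is X.Q at 0.180 M, half of that end value, which gives 52.2%, still more than my figure for east.

The forecast names west, with 1.5% in south-east, 29% in north-west, 51% in west and 46.5% in east, and says “Step 3 drains Q and X slowly, but this barely changes E”.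

The flasks give west on top: 51.3% in west, 46.7% in east, 29.5% in north-west and 1.46% in south-east. West ends with X.Q at 26.0% of the J charged. Its E stands at 89.2% of its ceiling. With 0.20 M of Z, the same reckoning puts the ceiling of west at 50.2%, and that share of it is 44.8%; the neighbour flask ends at 44.5%.

All constants were set for the occasion; no experiment stands behind them.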